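Numbering: lactone ring O1, C2 (carbonyl), C3=C4, C5, C6; side chain C1' to C10' outward from C6. The ring is cut at C5–C6 and O1–C2, because C2–C5 is a 1-oxygenated butadiene and C6=O1 an aldehyde carbonyl. One catalyst-controlled hetero-Diels–Alder reaction closes this ring as its methyl acetal, installs C3=C4 and sets C6, which is too remote from C4', C6' and C8' for substrate control. The precursor is the full-chain ynal: C6 formyl group, C1'–C2' alkyne, C4' silyl ether, syn C6',C8' acetonide. Afterwards the alkyne becomes the E alkene, C4' is acetylated, and hydrolysis plus lactol oxidation unveil the lactone.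

Key step: step 9

Assumption: the senses of induction follow the accepted models ((R)-BINAP on ruthenium gives the (R)-β-hydroxy ester, (R)-TRIP opens the aldehyde Re face, and the (1S,2R)-aminoindanol chromium complex mirrors the catalyst that turns simple aldehydes into (2S,6R)-dihydropyrans); if a sense were reversed on these substrates, the antipodal catalyst would be used.

Step 1
Reactants: 1 ethyl 3-oxo-5-phenylpentanoate
Product: 2 ethyl (3R)-3-hydroxy-5-phenylpentanoate
Conditions: H2 (10 bar), [RuCl(p-cymene)((R)-BINAP)]Cl (0.2 mol %), EtOH, 60 °C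
Reagents that add atoms: none
Why: Noyori asymmetric hydrogenation of a β-keto ester, in which the ester carbonyl chelates ruthenium and the (R)-BINAP ligand lets hydride reach only one ketone face, should set C8' as R while arene and ester stay untouched.

Step 2
Reactants: 2 ethyl (3R)-3-hydroxy-5-phenylpentanoate; 3 tert-butyl acetate
Product: 5 tert-butyl (5R)-5-hydroxy-3-oxo-7-phenylheptanoate, via lithium enolate of tert-butyl acetate 4 (not isolated)
Conditions: 3 (4 equiv), LiN(i-Pr)2 (4 equiv), THF, −78 °C; then 2, −78 → −10 °C; AcOH quench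
Reagents that add atoms: lithium diisopropylamide, [Li]N(C(C)C)C(C)C (lithium, present only in 4)
Why: Crossed Claisen condensation: the excess of hindered enolate 4 first takes the hydroxyl proton and then acylates at the ethyl ester, and the β-keto ester formed is stored as its enolate, so neither a second addition nor any change at C8' is expected.

Step 3
Reactants: 5 tert-butyl (5R)-5-hydroxy-3-oxo-7-phenylheptanoate
Product: 7 tert-butyl (3R,5R)-3,5-dihydroxy-7-phenylheptanoate (syn diol), via diethylboron chelate 6 (not isolated)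
Conditions: Et2BOMe (1.1 equiv), THF–MeOH (4:1), −78 °C; NaBH4 (1.1 equiv), −78 °C; then repeated evaporation from MeOH (boron leaves again as Et2BOMe)
Reagents that add atoms: diethyl(methoxy)borane, CCB(CC)OC (boron group, present only in 6)
Why: Narasaka–Prasad reduction: chelate 6 ties the C8' oxygen and the C6' ketone into a six-membered half-chair and borohydride attacks axially from outside, so C8' should dictate the 1,3-syn relationship and C6' forms as R.

Step 4
Reactants: 7 tert-butyl (3R,5R)-3,5-dihydroxy-7-phenylheptanoate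
Product: 8 tert-butyl 2-[(4R,6R)-2,2-dimethyl-6-(2-phenylethyl)-1,3-dioxan-4-yl]acetate
Conditions: Me2C(OMe)2 (3 equiv), camphorsulfonic acid (2 mol %), CH2Cl2, rt; Et3N quench
Reagents that add atoms: 2,2-dimethoxypropane, COC(C)(C)OC
Why: Acid-catalysed transketalisation is driven by release of methanol and gives the chair 1,3-dioxane with both side chains equatorial, masking both hydroxyls in one group without touching a stereocentre or the tert-butyl ester.

Step 5
Reactants: 8 tert-butyl 2-[(4R,6R)-2,2-dimethyl-6-(2-phenylethyl)-1,3-dioxan-4-yl]acetate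
Product: 10 2-[(4R,6R)-2,2-dimethyl-6-(2-phenylethyl)-1,3-dioxan-4-yl]acetaldehyde, via aluminium hemiacetal 9 (not isolated)
Conditions: i-Bu2AlH (1.15 equiv), CH2Cl2, −78 °C; MeOH, then aq. potassium sodium tartrate
Reagents that add atoms: diisobutylaluminium hydride, CC(C)C[AlH]CC(C)C (aluminium group, present only in 9)
Why: Partial reduction of an ester: the tetrahedral intermediate 9, held by the bulky tert-butoxy group and by chelation to the ring oxygen, should persist at −78 °C and release the aldehyde only on quenching, so over-reduction is avoided and no α-stereocentre is at risk.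

Step 6
Reactants: 10 2-[(4R,6R)-2,2-dimethyl-6-(2-phenylethyl)-1,3-dioxan-4-yl]acetaldehyde; 11 allenylboronic acid pinacol ester
Product: 13 (2R)-1-[(4S,6R)-2,2-dimethyl-6-(2-phenylethyl)-1,3-dioxan-4-yl]pent-4-yn-2-ol (C4' hydroxyl anti to C6' oxygen), via pinacol borate ester 12 (not isolated)
Conditions: 11 (1.5 equiv), (R)-TRIP [(R)-3,3'-bis(2,4,6-triisopropylphenyl)-1,1'-binaphthyl-2,2'-diyl hydrogen phosphate] (10 mol %), 4 Å MS, toluene, −20 °C; aqueous work-up
Reagents that add atoms: none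
Why: Chiral-phosphoric-acid-catalysed propargylboration: the allenylboronate reacts through a closed six-membered SE2' transition state, which gives only the homopropargylic (not allenic) carbinol, and the acid, hydrogen-bonded to a boronate oxygen and the formyl hydrogen, should open the Re face so that C4' forms as R, anti to C6', under catalyst control.

Step 7
Reactants: 13 (2R)-1-[(4S,6R)-2,2-dimethyl-6-(2-phenylethyl)-1,3-dioxan-4-yl]pent-4-yn-2-ol
Product: 14 tert-butyl-[(2R)-1-[(4R,6R)-2,2-dimethyl-6-(2-phenylethyl)-1,3-dioxan-4-yl]pent-4-yn-2-yl]oxy-dimethylsilane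
Conditions: TBSCl (1.3 equiv), imidazole (2.5 equiv), DMF, rt
Reagents that add atoms: tert-butyl(chloro)dimethylsilane, CC(C)(C)[Si](C)(C)Cl
Why: Imidazole-promoted silylation of the only free hydroxyl gives a base-stable, fluoride-labile ether that tolerates the coming organolithium step and leaves no acidic proton for the chromium catalyst.

Step 8
Reactants: 14 tert-butyl-[(2R)-1-[(4R,6R)-2,2-dimethyl-6-(2-phenylethyl)-1,3-dioxan-4-yl]pent-4-yn-2-yl]oxy-dimethylsilane
Product: 17 (5R)-5-[tert-butyl(dimethyl)silyl]oxy-6-[(4R,6R)-2,2-dimethyl-6-(2-phenylethyl)-1,3-dioxan-4-yl]hex-2-ynal, via lithium acetylide 15 (not isolated), via lithium hemiaminal alkoxide 16 (not isolated)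
Conditions: n-BuLi (1.05 equiv), THF, −78 °C; DMF (3 equiv), −78 → 0 °C; inverse quench into cold aq. KH2PO4–MTBE
Reagents that add atoms: N,N-dimethylformamide, CN(C)C=O; n-butyllithium, [Li]CCCC (lithium, present only in 15 and 16)
Why: Deprotonation of the terminal alkyne and formylation with DMF: adduct 16 keeps the aldehyde masked until the buffered inverse quench, which removes dimethylamine as its salt and so should prevent conjugate addition, alkyne-to-allene isomerisation and loss of the C4' silyloxy group.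

Step 9
Reactants: 17 (5R)-5-[tert-butyl(dimethyl)silyl]oxy-6-[(4R,6R)-2,2-dimethyl-6-(2-phenylethyl)-1,3-dioxan-4-yl]hex-2-ynal; 18 (E)-1-methoxybuta-1,3-diene
Product: 19 (2R,6S)-6-[(4R)-4-[tert-butyl(dimethyl)silyl]oxy-5-[(4R,6R)-2,2-dimethyl-6-(2-phenylethyl)-1,3-dioxan-4-yl]pent-1-ynyl]-2-methoxy-5,6-dihydro-2H-pyran (methoxy and alkynyl groups cis)
Conditions: 18 (4 equiv, also the medium), CrCl(C27H29NO2) (7.5 mol %; trivalent chromium chloride on the doubly deprotonated O,N,O imine from 3-(1-adamantyl)-2-hydroxy-5-methylbenzaldehyde and (1S,2R)-1-aminoindan-2-ol), powdered 4 Å MS, no further solvent, rt, 24–48 h; chromatography on Et3N-washed silica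
Reagents that add atoms: none
Why: Coordination of the formyl oxygen of 17 to trivalent chromium lowers the carbonyl LUMO, and diene 18 then adds across C6=O1 in a single, asynchronous [4+2] event with C5–C6 bond formation leading O1–C2 bond formation. The closest known reaction type is the hetero-Diels–Alder reaction of 1-methoxybutadiene with aliphatic aldehydes and conjugated ynals under tridentate Schiff-base chromium chlorides, here only applied to a longer chain. The one new ring, the six-membered dihydropyran O1–C2–C3=C4–C5–C6, is closed by intermolecular cycloaddition, both ring bonds arising in the same event. C6 (S) is controlled by the catalyst alone, whose indane backbone and adamantyl group should leave only the Si face of the bound carbonyl open and override the C4' centre four bonds away, while C2 (R, methoxy cis to the alkynyl group) follows from the endo transition state and is erased in step 13. The step needs chemoselectivity for C=O over C≡C and the regiochemistry C5 to C6: the first is secured by selective Lewis acid activation of the formyl group of a slim ynal that has no heterodiene option, the second by the methoxy-polarised diene, whose nucleophilic terminus C5 meets the carbonyl carbon. The silyl ether and acetonide offer no acidic proton and only hindered oxygen donors, so they should not poison the catalyst.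

Step 10
Reactants: 19 (2R,6S)-6-[(4R)-4-[tert-butyl(dimethyl)silyl]oxy-5-[(4R,6R)-2,2-dimethyl-6-(2-phenylethyl)-1,3-dioxan-4-yl]pent-1-ynyl]-2-methoxy-5,6-dihydro-2H-pyran
Product: 21 (2R,4E)-1-[(4S,6R)-2,2-dimethyl-6-(2-phenylethyl)-1,3-dioxan-4-yl]-5-[(2R,6S)-2-methoxy-5,6-dihydro-2H-pyran-6-yl]pent-4-en-2-ol, via (Z)-vinylsilane 20 (not isolated)
Conditions: (EtO)3SiH (1.3 equiv), [Cp*Ru(MeCN)3]PF6 (3 mol %), CH2Cl2, 0 °C → rt; solvent exchanged for THF; n-Bu4NF (4 equiv), CuI (0.5 equiv), rt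
Reagents that add atoms: triethoxysilane, CCO[SiH](OCC)OCC (silicon group, present only in 20)
Why: Ruthenium-catalysed trans-hydrosilylation followed by copper-assisted fluoride protodesilylation with retention: anti addition of H and Si gives 20 (either regioisomer leads to the same alkene), C–Si cleavage should leave the E-C1'=C2' alkene, the same fluoride removes the C4' silyl ether, and ring alkene, acetal and acetonide are inert to both reagents.

Step 11
Reactants: 21 (2R,4E)-1-[(4S,6R)-2,2-dimethyl-6-(2-phenylethyl)-1,3-dioxan-4-yl]-5-[(2R,6S)-2-methoxy-5,6-dihydro-2H-pyran-6-yl]pent-4-en-2-ol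
Product: 22 (2R,4E)-1-[(4R,6R)-2,2-dimethyl-6-(2-phenylethyl)-1,3-dioxan-4-yl]-5-[(2R,6S)-2-methoxy-5,6-dihydro-2H-pyran-6-yl]pent-4-en-2-yl acetate
Conditions: Ac2O (2 equiv), DMAP (5 mol %), pyridine–CH2Cl2, 0 °C → rt
Reagents that add atoms: acetic anhydride, CC(=O)OC(C)=O
Why: DMAP-catalysed acetylation of the single free hydroxyl proceeds with retention at C4' because only the O–H bond is broken, and the acetal and acetonide are stable to these mildly basic conditions.

Step 12
Reactants: 22 (2R,4E)-1-[(4R,6R)-2,2-dimethyl-6-(2-phenylethyl)-1,3-dioxan-4-yl]-5-[(2R,6S)-2-methoxy-5,6-dihydro-2H-pyran-6-yl]pent-4-en-2-yl acetate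
Product: 23 (1E,4R,6R,8R)-6,8-dihydroxy-1-[(6S)-2-hydroxy-5,6-dihydro-2H-pyran-6-yl]-10-phenyldec-1-en-4-yl acetate (lactol, both C2 anomers)
Conditions: 0.5 M aq. HCl–THF (1:3), 0 °C → rt; neutralised to pH 7 with NaHCO3; crude product carried on
Reagents that add atoms: water, O
Why: Acid-catalysed hydrolysis through stabilised oxocarbenium ions cleaves the ketal and the allylic methyl acetal far faster than the secondary acetate, so a single operation should free both hydroxyls and the C2 lactol without breaking any C–O bond at a stereocentre.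

Step 13
Reactants: 23 (1E,4R,6R,8R)-6,8-dihydroxy-1-[(6S)-2-hydroxy-5,6-dihydro-2H-pyran-6-yl]-10-phenyldec-1-en-4-yl acetate
Product: 24 (1E,4R,6R,8R)-6,8-dihydroxy-1-[(6S)-2-oxo-5,6-dihydro-2H-pyran-6-yl]-10-phenyldec-1-en-4-yl acetate (target)
Conditions: activated MnO2 (20 equiv), CH2Cl2, rt; filtration through Celite
Reagents that add atoms: none
Why: Chemoselective MnO2 oxidation: only the lactol hydroxyl at C2 is allylic (to C3=C4), so it should be oxidised to the conjugated lactone while the isolated C6' and C8' carbinols, the acetate and both alkenes remain, and the C2 stereocentre disappears.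

Compound list
1 | ethyl 3-oxo-5-phenylpentanoate | CCOC(=O)CC(=O)CCc1ccccc1 | starting material
2 | ethyl (3R)-3-hydroxy-5-phenylpentanoate | CCOC(=O)C[C@H](O)CCc1ccccc1 | intermediate
3 | tert-butyl acetate | CC(=O)OC(C)(C)C | starting material
4 | lithium enolate of tert-butyl acetate | C=C(O[Li])OC(C)(C)C | intermediate
5 | tert-butyl (5R)-5-hydroxy-3-oxo-7-phenylheptanoate | CC(C)(C)OC(=O)CC(=O)C[C@H](O)CCc1ccccc1 | intermediate
6 | diethylboron chelate of 5 (O-diethylboryl at the C8' oxygen, ketone oxygen coordinated to boron) | CCB(CC)O[C@H](CCc1ccccc1)CC(=O)CC(=O)OC(C)(C)C | intermediate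
7 | tert-butyl (3R,5R)-3,5-dihydroxy-7-phenylheptanoate | CC(C)(C)OC(=O)C[C@H](O)C[C@H](O)CCc1ccccc1 | intermediate
8 | tert-butyl 2-[(4R,6R)-2,2-dimethyl-6-(2-phenylethyl)-1,3-dioxan-4-yl]acetate | CC(C)(C)OC(=O)C[C@H]1C[C@@H](CCc2ccccc2)OC(C)(C)O1 | intermediate
9 | diisobutylaluminium hemiacetal of 8 (hemiacetal carbon unassigned) | CC(C)C[Al](CC(C)C)OC(C[C@H]1C[C@@H](CCc2ccccc2)OC(C)(C)O1)OC(C)(C)C | intermediate
10 | 2-[(4R,6R)-2,2-dimethyl-6-(2-phenylethyl)-1,3-dioxan-4-yl]acetaldehyde | O=CC[C@H]1C[C@@H](CCc2ccccc2)OC(C)(C)O1 | intermediate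
11 | allenylboronic acid pinacol ester | C=C=CB1OC(C)(C)C(C)(C)O1 | starting material
12 | pinacol borate ester of 13 | CC1(C)OB(O[C@H](CC#C)C[C@H]2C[C@@H](CCc3ccccc3)OC(C)(C)O2)OC1(C)C | intermediate
13 | (2R)-1-[(4S,6R)-2,2-dimethyl-6-(2-phenylethyl)-1,3-dioxan-4-yl]pent-4-yn-2-ol | O[C@H](CC#C)C[C@H]1C[C@@H](CCc2ccccc2)OC(C)(C)O1 | intermediate
14 | tert-butyl-[(2R)-1-[(4R,6R)-2,2-dimethyl-6-(2-phenylethyl)-1,3-dioxan-4-yl]pent-4-yn-2-yl]oxy-dimethylsilane | CC(C)(C)[Si](C)(C)O[C@H](CC#C)C[C@H]1C[C@@H](CCc2ccccc2)OC(C)(C)O1 | intermediate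
15 | lithium acetylide of 14 | CC(C)(C)[Si](C)(C)O[C@H](CC#C[Li])C[C@H]1C[C@@H](CCc2ccccc2)OC(C)(C)O1 | intermediate
16 | lithium hemiaminal alkoxide from 15 and DMF (hemiaminal carbon unassigned) | CC(C)(C)[Si](C)(C)O[C@H](CC#CC(O[Li])N(C)C)C[C@H]1C[C@@H](CCc2ccccc2)OC(C)(C)O1 | intermediate
17 | (5R)-5-[tert-butyl(dimethyl)silyl]oxy-6-[(4R,6R)-2,2-dimethyl-6-(2-phenylethyl)-1,3-dioxan-4-yl]hex-2-ynal | CC(C)(C)[Si](C)(C)O[C@H](CC#CC=O)C[C@H]1C[C@@H](CCc2ccccc2)OC(C)(C)O1 | intermediate
18 | (E)-1-methoxybuta-1,3-diene | CO/C=C/C=C | starting material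
19 | (2R,6S)-6-[(4R)-4-[tert-butyl(dimethyl)silyl]oxy-5-[(4R,6R)-2,2-dimethyl-6-(2-phenylethyl)-1,3-dioxan-4-yl]pent-1-ynyl]-2-methoxy-5,6-dihydro-2H-pyran (cis) | CC(C)(C)[Si](C)(C)O[C@H](CC#C[C@@H]1CC=C[C@H](OC)O1)C[C@H]2C[C@@H](CCc3ccccc3)OC(C)(C)O2 | intermediate
20 | (Z)-vinylsilane from 19: H at C1' and Si(OEt)3 at C2' added anti, C3' and C6 trans, sp3 centres as in 19 (drawn regioisomer; the C1'-silyl isomer converges) | CC(C)(C)[Si](C)(C)O[C@H](C/C([Si](OCC)(OCC)OCC)=C/[C@@H]1CC=C[C@H](OC)O1)C[C@H]2C[C@@H](CCc3ccccc3)OC(C)(C)O2 | intermediate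
21 | (2R,4E)-1-[(4S,6R)-2,2-dimethyl-6-(2-phenylethyl)-1,3-dioxan-4-yl]-5-[(2R,6S)-2-methoxy-5,6-dihydro-2H-pyran-6-yl]pent-4-en-2-ol | O[C@H](C/C=C/[C@@H]1CC=C[C@H](OC)O1)C[C@H]2C[C@@H](CCc3ccccc3)OC(C)(C)O2 | intermediate
22 | (2R,4E)-1-[(4R,6R)-2,2-dimethyl-6-(2-phenylethyl)-1,3-dioxan-4-yl]-5-[(2R,6S)-2-methoxy-5,6-dihydro-2H-pyran-6-yl]pent-4-en-2-yl acetate | CC(=O)O[C@H](C/C=C/[C@@H]1CC=C[C@H](OC)O1)C[C@H]2C[C@@H](CCc3ccccc3)OC(C)(C)O2 | intermediate
23 | (1E,4R,6R,8R)-6,8-dihydroxy-1-[(6S)-2-hydroxy-5,6-dihydro-2H-pyran-6-yl]-10-phenyldec-1-en-4-yl acetate (both C2 anomers) | CC(=O)O[C@H](C/C=C/[C@@H]1CC=CC(O)O1)C[C@H](O)C[C@H](O)CCc1ccccc1 | intermediate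
24 | (1E,4R,6R,8R)-6,8-dihydroxy-1-[(6S)-2-oxo-5,6-dihydro-2H-pyran-6-yl]-10-phenyldec-1-en-4-yl acetate | CC(=O)O[C@H](C/C=C/[C@@H]1CC=CC(=O)O1)C[C@H](O)C[C@H](O)CCc1ccccc1 | target

Total step count: 13. Longest linear sequence: 13 steps (1 to 24).

Steps most likely to fail

Step 9.
- **Risk:** Turnover may be slow because the ether oxygens of the long chain compete with the formyl group for chromium. Uncatalysed cycloaddition (at C=O without facial bias, or at the C≡C bond) and diene polymerisation would then gain ground.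
- **Fallback:** The ring is built by allylation and metathesis instead of cycloaddition. It sets out from 17 and comes back at 24.
- Brown allylation of 17 with (−)-Ipc2B(allyl), made from (−)-Ipc2BOMe and allylMgBr (Et2O, −78 °C, then NaOH/H2O2), should attack the Si face and give the (6S)-propargylic homoallylic alcohol F1.
- NaAlH2(OCH2CH2OMe)2 in THF performs the alkoxide-directed trans reduction to the E-allylic alcohol F2.
- Acryloyl chloride and Et3N give the acrylate F3.
- Ring-closing metathesis with the second-generation Grubbs catalyst, RuCl2(=CHPh)(PCy3)(SIMes), in refluxing CH2Cl2 closes the silyl-protected lactone F4.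
- Buffered HF·pyridine frees the hydroxy lactone F5, and Ac2O in pyridine gives the acetate acetonide F6.
- 80 % aqueous AcOH removes the acetonide to give 24.

Step 10.
- **Risk:** The cationic ruthenium/silane pair may ionise or reduce the allylic acetal. C–Si cleavage beside the branched C6 may also be incomplete, with erosion of alkene geometry.
- **Fallback:** Hydroxyl-directed hydroalumination replaces hydrosilylation. It sets out from 19 and comes back at 24.
- Pyridinium p-toluenesulfonate in acetone–water (the acetone keeps the acetonide in place) hydrolyses the methyl acetal to the alkynyl lactol F7.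
- Luche reduction (NaBH4, CeCl3·7H2O, MeOH) of its open hydroxy-enal form gives the (Z)-enyne diol F8, whose C6 hydroxyl is now propargylic.
- NaAlH2(OCH2CH2OMe)2 in THF gives the (Z,E)-diene diol F9.
- TEMPO with PhI(OAc)2 oxidises the primary allylic alcohol selectively, and then the derived lactol, to F4. F4 is carried through F5 and F6 to 24 as described for step 9.

Step 6.
- **Risk:** The catalyst may discriminate weakly between the faces of an unbranched, β-oxygenated aliphatic aldehyde, or turn over slowly at low temperature.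
- **Fallback:** No asymmetric catalysis is used; the wrong epimer is separated and inverted. It sets out from 10 and comes back at 13.
- A Barbier reaction (Zn dust, propargyl bromide, THF–aq. NH4Cl) gives both C4' epimers.
- Chromatography delivers 13 and the (4'S)-epimeric alcohol F10.
- Mitsunobu reaction of F10 (4-nitrobenzoic acid, PPh3, DIAD, toluene) inverts C4' to the (4'R)-4-nitrobenzoate F11.
- K2CO3 in MeOH releases further 13.

Further compounds
F1 | step 9 | (4S,8R)-8-[tert-butyl(dimethyl)silyl]oxy-9-[(4R,6R)-2,2-dimethyl-6-(2-phenylethyl)-1,3-dioxan-4-yl]non-1-en-5-yn-4-ol | CC(C)(C)[Si](C)(C)O[C@H](CC#C[C@@H](O)CC=C)C[C@H]1C[C@@H](CCc2ccccc2)OC(C)(C)O1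
F2 | step 9 | (4S,5E,8R)-8-[tert-butyl(dimethyl)silyl]oxy-9-[(4R,6R)-2,2-dimethyl-6-(2-phenylethyl)-1,3-dioxan-4-yl]nona-1,5-dien-4-ol | CC(C)(C)[Si](C)(C)O[C@H](C/C=C/[C@@H](O)CC=C)C[C@H]1C[C@@H](CCc2ccccc2)OC(C)(C)O1
F3 | step 9 | (4S,5E,8R)-8-[tert-butyl(dimethyl)silyl]oxy-9-[(4R,6R)-2,2-dimethyl-6-(2-phenylethyl)-1,3-dioxan-4-yl]nona-1,5-dien-4-yl prop-2-enoate | CC(C)(C)[Si](C)(C)O[C@H](C/C=C/[C@@H](OC(=O)C=C)CC=C)C[C@H]1C[C@@H](CCc2ccccc2)OC(C)(C)O1
F4 | step 9 | (6S)-6-[(1E,4R)-4-[tert-butyl(dimethyl)silyl]oxy-5-[(4R,6R)-2,2-dimethyl-6-(2-phenylethyl)-1,3-dioxan-4-yl]pent-1-enyl]-5,6-dihydro-2H-pyran-2-one | CC(C)(C)[Si](C)(C)O[C@H](C/C=C/[C@@H]1CC=CC(=O)O1)C[C@H]2C[C@@H](CCc3ccccc3)OC(C)(C)O2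
F5 | step 9 | (6S)-6-[(1E,4R)-5-[(4S,6R)-2,2-dimethyl-6-(2-phenylethyl)-1,3-dioxan-4-yl]-4-hydroxypent-1-enyl]-5,6-dihydro-2H-pyran-2-one | O[C@H](C/C=C/[C@@H]1CC=CC(=O)O1)C[C@H]2C[C@@H](CCc3ccccc3)OC(C)(C)O2
F6 | step 9 | (2R,4E)-1-[(4R,6R)-2,2-dimethyl-6-(2-phenylethyl)-1,3-dioxan-4-yl]-5-[(6S)-2-oxo-5,6-dihydro-2H-pyran-6-yl]pent-4-en-2-yl acetate | CC(=O)O[C@H](C/C=C/[C@@H]1CC=CC(=O)O1)C[C@H]2C[C@@H](CCc3ccccc3)OC(C)(C)O2
F7 | step 10 | (6S)-6-[(4R)-4-[tert-butyl(dimethyl)silyl]oxy-5-[(4R,6R)-2,2-dimethyl-6-(2-phenylethyl)-1,3-dioxan-4-yl]pent-1-ynyl]-5,6-dihydro-2H-pyran-2-ol (both anomers) | CC(C)(C)[Si](C)(C)O[C@H](CC#C[C@@H]1CC=CC(O)O1)C[C@H]2C[C@@H](CCc3ccccc3)OC(C)(C)O2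
F8 | step 10 | (2Z,5S,9R)-9-[tert-butyl(dimethyl)silyl]oxy-10-[(4R,6R)-2,2-dimethyl-6-(2-phenylethyl)-1,3-dioxan-4-yl]dec-2-en-6-yne-1,5-diol | CC(C)(C)[Si](C)(C)O[C@H](CC#C[C@@H](O)C/C=C\CO)C[C@H]1C[C@@H](CCc2ccccc2)OC(C)(C)O1
F9 | step 10 | (2Z,5S,6E,9R)-9-[tert-butyl(dimethyl)silyl]oxy-10-[(4R,6R)-2,2-dimethyl-6-(2-phenylethyl)-1,3-dioxan-4-yl]deca-2,6-diene-1,5-diol | CC(C)(C)[Si](C)(C)O[C@H](C/C=C/[C@@H](O)C/C=C\CO)C[C@H]1C[C@@H](CCc2ccccc2)OC(C)(C)O1
F10 | step 6 | (2S)-1-[(4S,6R)-2,2-dimethyl-6-(2-phenylethyl)-1,3-dioxan-4-yl]pent-4-yn-2-ol | O[C@@H](CC#C)C[C@H]1C[C@@H](CCc2ccccc2)OC(C)(C)O1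
F11 | step 6 | (2R)-1-[(4R,6R)-2,2-dimethyl-6-(2-phenylethyl)-1,3-dioxan-4-yl]pent-4-yn-2-yl 4-nitrobenzoate | O=C(O[C@H](CC#C)C[C@H]1C[C@@H](CCc2ccccc2)OC(C)(C)O1)c3ccc(cc3)[N+](=O)[O-]
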